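(The earlier runs and the new flask come from a simulation with made-up constants, noise included.)

The pitfall in repeating Monday's run at half the charge is to halve its first-order constant along with the catalyst concentration and trust the result.

| setting | Monday's | north-east | south-east |
|---|---|---|---|
| left-handed substrate | 40 mM | 20 mM | 20 mM |
| right-handed substrate | 40 mM | 20 mM | 20 mM |
| gas | 1.6 mM (held) | 1.6 mM (held) | 1.6 mM (held) |
| free catalyst | 15 mol% | 15 mol% | 15 mol% |
| remark | run made earlier |  |  |
| time |  | 50 min | 12 min |

Monday's run (percent of the left-handed substrate and right-handed substrate together charged)

| time / min | right-handed substrate / % | left-handed substrate / % | left-handed product / % |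
|---|---|---|---|
| 0.417 | 49.3 | 45.0 | 1.8 |
| 1.00 | 48.9 | 43.3 | 3.6 |
| 2.00 | 48.2 | 39.4 | 6.4 |
| 5.00 | 47.1 | 30.8 | 16.2 |

(readings scatter by 0.5 percentage points)

- free catalyst is single-handed; left-handed substrate and right-handed substrate are mirror images of each other, charged as a racemate, each of them at the stated concentration
- at the start none of reagent is dissolved
- steps under discussion: left-handed substrate <-> right-handed substrate; reagent + catalyst intermediate B -> free catalyst + right-handed product; reagent + catalyst intermediate A -> free catalyst + left-handed product; gas <-> reagent; free catalyst + right-handed substrate <-> catalyst intermediate B; free catalyst <-> dormant form; free catalyst + left-handed substrate <-> catalyst intermediate A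
- an excess is the difference of the two amounts in percent of their sum
- an excess is below zero if the other one leads
- no earlier run changes the charge of free catalyst; that part of a forecast is a guess

1. the winner by excess of right-handed substrate over left-handed substrate among what is left of the two; "neither" if no more than 2 percentage points parts them (north-east / south-east / neither)
2. excess of right-handed substrate over left-handed substrate among what is left of the two at the end, north-east
3. excess of right-handed substrate over left-handed substrate among what is left of the two at the end, south-east

At this loading the catalyst is 7.50% of the two substrates together. Monday's last reading gives the turnovers per minute, which is left-handed product made per catalyst per minute: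

16.2% / 7.50% / 5.00 min = 0.432 min⁻¹

This turnover rate serves as a clock. The left-handed substrate needs 6.67 turnovers, so at this rate it lasts 15.4 min. Monday's loss ratio, right-handed substrate lost per left-handed substrate lost, is 0.151.

The first way counts turnovers, ignores bound forms and assumes the same rate in south-east:

left-handed product = 0.432 min⁻¹ × 12 min × 7.50% = 38.9%

c(left-handed substrate) = 11.1%, c(right-handed substrate) = 44.1%, excess = 59.7%

The second way is pseudo-first-order. Monday's left-handed substrate gives a constant of 0.0827 min⁻¹, which halves to 0.0414 min⁻¹ in south-east:

c(left-handed substrate) = 30.4%, c(right-handed substrate) = 47.0%, excess = 21.4%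

The two ways part by 38 percentage points, so one of them cheats. The second needs the rate to fall with c(left-handed substrate), which sinks from 45.0% to 30.8% on Monday. Yet left-handed product forms at 0.0327 min⁻¹ of the charge late in that run and at 0.0291 min⁻¹ early on, and with readings scattering by 0.5 points these two slopes do not part, so Monday's readings show no clear fall in rate. The balance also lacks 5.90% of the charge at 5.00 min, against 7.50% of catalyst. That gap is the reading to watch. The reckoning here keeps the count, 59.7% for south-east, as a judgement and not a proof. South-east stops before the clock runs out, and north-east runs far past it, so north-east should lead, though the count gives no figure for its residue.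

The forecast, lower for south-east than this count, gives 78% for north-east and 33% for south-east, with north-east ahead: “The longer run should still lead.”

The flasks give 93.3% in north-east and 60.7% in south-east, so north-east leads.

    left-handed substrate ⇌ right-handed substrate (k = 8.23 × 10⁻⁵ s⁻¹)
    reagent + catalyst intermediate B → free catalyst + right-handed product (k = 2.29 L mol⁻¹ s⁻¹)
    reagent + catalyst intermediate A → free catalyst + left-handed product (k = 22.0 L mol⁻¹ s⁻¹)
    gas ⇌ reagent, rate k4*(csat - [reagent]) (kL = 0.0465 s⁻¹)
    free catalyst + right-handed substrate ⇌ catalyst intermediate B (K = 29.0 L mol⁻¹, k = 43.6 L mol⁻¹ s⁻¹)
    free catalyst ⇌ dormant form (K = 2.92, k = 0.00241 s⁻¹)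
    free catalyst + left-handed substrate ⇌ catalyst intermediate A (K = 110 L mol⁻¹, k = 68.2 L mol⁻¹ s⁻¹)

South-east holds 39.1% left-handed product at 12.0 min, against the 38.9% counted. The clock's 15.4 min can be tried on south-east left until 20 min, a later time. That flask has 8.0% of its charged left-handed substrate still unbound.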